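The earlier runs and the new flask are simulated with constants of no real substance; the scatter is artificial.

At late times both earlier runs stood still. The starting complex read 0.5% in south and 0% in west, so I asked how much of each product the ligand could pay for.

| flask | starting complex | incoming ligand | remark | time |
|---|---|---|---|---|
| south | 2 mM | 2.5 mM | run made earlier |  |
| west | 2 mM | 3.8 mM | run made earlier |  |
| flask | 2.0 mM | 5.00 mM |  | 15 min |

- south (time / min: starting complex / %, complex with one exchanged / %, complex with three exchanged / %): 1.00: 2.3, 76.8, 8.3; 1.33: 2.0, 76.0, 8.4; 2.00: 1.2, 75.2, 9.5; 3.00: 0.2, 74.2, 10.9; 5.00: 0.5, 72.8, 10.1; 8.00: 0.4, 73.6, 10.9; 12.0: 0.5, 73.3, 10.0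
- west (time / min: starting complex / %, complex with one exchanged / %, complex with three exchanged / %): 0.667: 0, 66.5, 22.8; 2.00: 0.9, 51.7, 37.5; 3.00: 0, 49.4, 40.0; 5.00: 0.2, 48.9, 42.0; 8.00: 0, 48.5, 40.9; 10.0: 0.1, 48.8, 42.5; 12.0: 0, 48.3, 41.2

(standard deviation of a reading: 0.5 percentage points)

- the analysis behind the earlier runs scatters by 0.5 percentage points, standard deviation
- the reaction counts as stopped when no species that holds the starting complex changes by six tenths of a point or more over the second half of the time

1. which holds at 15 min: what has brought the reaction to rest, or that it has not come to rest (all of the starting complex has reacted / it is still moving)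
2. share of the starting complex used up at 15 min
3. complex with one exchanged at 15 min, in percent of the starting complex charged
4. complex with three exchanged at 15 min, in percent of the starting complex charged

I wrote Ma and Mc for the complexes with one and three exchanged, as percent of the starting complex charged. E is charged incoming ligand over charged starting complex, 2.50 in the new flask. Suppose each complex ends as Ma or Mc and the incoming ligand, the limiting reagent, is used up:

Ma + Mc = 100%

Ma + 3 Mc = 100E %

Mc = (E − 1)/2 = 75.0%

This is the ligand ceiling, my bound from above. At its last reading south read 2.5 percentage points under its own ceiling and west read 3.8 points under, so the gap read wider in west. For my bound from below I took the straight line through the two last Mc readings: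

Mc = 70.0%

Its gap of 5 points is wider than either read gap. West had levelled by 5.00 min, well before 15 min.

The forecast said that all of the starting complex has reacted, with 99.8% used up, Mc 71% and Ma 23%: “That growth stops once the ligand is spent.” Its Mc lay inside my bracket.

In the flask, all of the starting complex has reacted, with 100% used up, Ma 21.7% and Mc 73.6%. The forecast held.

    starting complex + complex with one exchanged → side product (k = 2.89 L mol⁻¹ s⁻¹)
    complex with one exchanged + incoming ligand → leaving ligand + complex with two exchanged (k = 8.47 L mol⁻¹ s⁻¹)
    starting complex + incoming ligand → leaving ligand + complex with one exchanged (k = 118 L mol⁻¹ s⁻¹)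
    complex with two exchanged + incoming ligand → leaving ligand + complex with three exchanged (k = 61.3 L mol⁻¹ s⁻¹)

The flask's Mc stood 1.4 points under the ceiling, with complex with two exchanged at 3.47%, side product at 1.30% and incoming ligand at 0.012% of its charge. I then reckoned a neighbouring flask, the same flask with 0.80 mM of starting complex. Its E is 6.25, and its ceiling reckons to 262%, above the 100% charged. So in the neighbouring flask the starting complex ran out first, at 0%. Full conversion to Mc there takes 3 ligands per complex and reckons to leave 52.0% of the incoming ligand. The neighbouring flask gave Mc 99.6%, with incoming ligand left at 52%.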